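## Analysis of the target

CNP0222748.1 (15), C45H62O4, is an octacyclic adduct of a 24-nor-friedelane triterpene of the pristimerin type (rings A to E, methyl ester at C29) and a guaiane sesquiterpene (primed atoms: five-membered ring C1′ to C5′, seven-membered ring C1′, C5′ to C10′). The two halves are joined by a 1,4-benzodioxane whose oxygens are O2 and O3 of aromatic ring A. The triterpene half has the six stereocentres of pristimerin (C9, C13, C14, C17, C18, C20) and in addition C8 (α-H) next to a C6=C7 styrene bond. The sesquiterpene half has C7′ (S, isopropenyl) and C10′ (R, methyl) cis on the seven-membered ring; as drawn, both are antipodal to the corresponding centres of commercial (−)-guaiol, so natural guaianes cannot be used. C3′ (R) and the quaternary C4′ (S) carry the two ether oxygens, cis to each other and on the same face as the C10′ methyl. The regiochemistry is the crowded one: the hindered O3 (next to the C4 aryl methyl) sits on quaternary C4′ and the open O2 on secondary C3′. The feature the route is built on is that C4′ is allylic to the tetrasubstituted C1′=C5′ bond shared by the five- and seven-membered rings, so the C4′–O3 bond is the allylic-transposition image of a C1′ tertiary carbinol flanked by a C4′=C5′ bond, which is the substitution pattern of a 4-hydroxycyclopent-2-enone. The difficulty is to join two hindered terpenes with control of which oxygen goes to which carbon and of the face of the five-membered ring, when the nearest sesquiterpene stereocentre (C10′) is four bonds from C3′ and C4′; the tertiary allylic aryl ether, the isopropenyl group, the styrene and the air-sensitive catechol precursors limit the conditions.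

## Retrosynthetic reasoning

15 to 14. The C6=C7 bond with the C8 hydrogen is taken back to the deconjugated C7=C8 isomer 14. This lets the triterpene travel in the pattern that hydride reduction of the quinone methide gives. The forward step is a base-mediated olefin migration into conjugation with ring A, with protonation of C8 on the open α face.

14 to 13 (key disconnection). The O3–C4′ bond is cut with allylic transposition: C4′ becomes one terminus of a C1′–C5′–C4′ allyl cation that comes from a tertiary allylic alcohol at C1′, and O3 carries a 4-methoxybenzyl group. This bond is cut last, and not together with O2–C3′, because an intramolecular closure onto C4′ can only give the cis-fused dioxane. C4′ therefore takes its configuration from C3′ and not from the remote C10′. The forward step must ionise the C1′ carbinol (either epimer), unmask O3 and close the six-membered ring at C4′ only.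

13 to 9 and 12. The O2–C3′ bond is cut as an SN2 etherification with inversion (Mitsunobu). This is the convergent point: the sesquiterpene arrives as diol 9, whose C3′ carbinol is the one centre set by a chiral reagent, and the triterpene as phenol 12 with only O2 free.

12 to 11 to 10. The two catechol oxygens are told apart without a selective step: in pristimerin 10 only O3 bears a hydrogen, so it is alkylated first (11), and hydride reduction of the quinone methide then reveals O2 as the only phenol (12).

9 to 8. The C3′ carbinol comes from the C3′ ketone of hydroxy enone 8 by a reagent-controlled reduction, so its configuration does not depend on the uncontrolled C1′ centre.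

8 to 7. The five-membered ring is opened at C1′–C2′: 8 is the intramolecular aldol product of ene-1,4-dione 7. This one fold delivers the C1′ carbinol (the future leaving group), the C3′ carbonyl and the C4′=C5′ bond.

7 to 6 to 4 and 5. The C4′–C5′ bond comes from an aldol addition of cycloheptanone 4 to butane-2,3-dione 5 (adduct 6), followed by dehydration.

4 to 2 to 1. The seven-membered ring, with C7′ and C10′ already cis, is the one-carbon ring expansion product of cis-dihydrocarvone 2. Compound 2 comes from (S)-carvone 1 by an enzymatic C=C reduction that fixes the methyl-bearing centre independently of the isopropenyl centre.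

## Alternatives that were turned down

Alternative 1: the textbook, biomimetic cut of both C–O bonds at once. The forward key step is an inverse-demand hetero-Diels–Alder reaction between o-quinone A1 (the 8α-H o-quinone tautomer of 10) and cyclopentadiene A2, adding across C3′=C4′. It was turned down for four reasons.
- The two faces of C3′=C4′ differ only through the C10′ methyl four bonds away, and the target needs attack on the face that carries that pseudo-axial methyl. Nothing in A2 secures this, and a mixture or the wrong diastereomer is the likely result.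
- A2 is a 1,2,3-trisubstituted cyclopentadiene that equilibrates by 1,5-hydrogen shifts to dienes that would give constitutional isomers.
- A1 is a minor tautomer that must be made and trapped in situ, and carbon-centred cycloaddition modes compete.
- Making A2 costs about as many steps as diol 9.

Alternative 2: a double Tsuji–Trost annulation. Catechol A3 and bis-carbonate A4 would be joined by zerovalent palladium, the first substitution at C3′ and the second at C4′ through a C1′–C5′–C4′ π-allyl complex. It was turned down for three reasons.
- The double-inversion mechanism needs the C1′ and C3′ leaving groups cis, but the C1′ carbinol cannot be set with control.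
- A tertiary carbonate next to a quaternary centre is hard to make, and both π-allyl termini are fully substituted, so ionisation would be slow.
- The free catechol is air-sensitive and leaves open which oxygen reacts first.

Alternative 3: build both carbocycles of the sesquiterpene in one step. A rhodium-catalysed allenic Pauson–Khand reaction of allene-yne A5 would give dienone A6. It was turned down for three reasons.
- C10′ becomes sp2 and would have to be re-created by a 1,6-reduction under remote control from C7′.
- A6 lacks the C1′ oxygen, so the dioxane closure would need an oxidative C–H step or a cyclopentadiene, which leads back to the problems of Alternative 1.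
- The isopropenyl group is a competing ene partner for the alkyne, and the repair steps after the cyclisation cost more than it saves.

Key step: step 10

Assumption: pristimerin (10) is bought as the isolated natural product and supplies the carbon stereocentres of the triterpene half.
Remark: C1′ of 8, 9 and 13 forms as an epimer mixture and is left open in their SMILES, because both epimers give the same allyl cation in step 10.

## Route

Step 1
Reactants: 1 (S)-carvone
Product: 2 (2R,5S)-2-methyl-5-(prop-1-en-2-yl)cyclohexan-1-one (cis-dihydrocarvone)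
Conditions: ene-reductase (Old Yellow Enzyme 1), NADP+ (cat.), glucose dehydrogenase, D-glucose, phosphate buffer pH 7.0, 30 °C
Reagents that add atoms: none
Why: Ene-reductases of the Old Yellow Enzyme family reduce the activated C=C bond by anti addition of hydride to C3 and a proton to C2; the enzyme, not the remote isopropenyl centre, should fix C2 as R, which gives the cis isomer that chemical conjugate reduction does not favour.

Step 2
Reactants: 2 (2R,5S)-2-methyl-5-(prop-1-en-2-yl)cyclohexan-1-one
Product: 4 (2R,5S)-2-methyl-5-(prop-1-en-2-yl)cycloheptan-1-one, via α-silyl ketone 3 (not isolated)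
Conditions: TMSCHN2, Sc(OTf)3 (10 mol %), CH2Cl2, −78 → 0 °C; then 1 M HCl, THF, 0 °C
Reagents that add atoms: trimethylsilyldiazomethane, C[Si](C)(C)C=[N+]=[N-]
Why: Lewis acid-promoted diazoalkane homologation (Tiffeneau–Demjanov type) in which the less substituted α-carbon migrates, so the new CH2 enters on the side away from the methyl-bearing centre, which is not touched at low temperature; acid work-up removes silicon from the β-keto silane.

Step 3
Reactants: 4 (2R,5S)-2-methyl-5-(prop-1-en-2-yl)cycloheptan-1-one; 5 butane-2,3-dione
Product: 6 (2R,5S)-7-(2-hydroxy-3-oxobutan-2-yl)-2-methyl-5-(prop-1-en-2-yl)cycloheptan-1-one (mixture at the two new centres)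
Conditions: LiN(iPr)2, THF, −78 °C; then 5 (excess), −78 °C; AcOH quench at −78 °C
Reagents that add atoms: none
Why: Kinetic deprotonation at the unhindered α′-methylene and not at the methine, then aldol addition to the very electrophilic 1,2-diketone; the cold quench should prevent retro-aldol cleavage and epimerisation of the methyl-bearing centre.

Step 4
Reactants: 6 (2R,5S)-7-(2-hydroxy-3-oxobutan-2-yl)-2-methyl-5-(prop-1-en-2-yl)cycloheptan-1-one
Product: 7 (2R,5S)-2-methyl-7-(3-oxobutan-2-ylidene)-5-(prop-1-en-2-yl)cycloheptan-1-one (ene-1,4-dione, E/Z mixture, Z isomer drawn)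
Conditions: MsCl, Et3N, CH2Cl2, 0 °C → rt
Reagents that add atoms: none
Why: Sulfonylation and E1cB loss of the tertiary β-hydroxyl of a β-hydroxy ketone give the fully conjugated ene-dione; the weak amine base should not enolise the ring ketone towards the methyl-bearing centre.

Step 5
Reactants: 7 (2R,5S)-2-methyl-7-(3-oxobutan-2-ylidene)-5-(prop-1-en-2-yl)cycloheptan-1-one
Product: 8 (5S,8R)-8a-hydroxy-3,8-dimethyl-5-(prop-1-en-2-yl)-4,5,6,7,8,8a-hexahydroazulen-2(1H)-one (1′-hydroxyguaia-4′,11′-dien-3′-one, both C1′ epimers)
Conditions: K2CO3 (0.3 equiv), MeOH, 0 °C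
Reagents that add atoms: none
Why: Intramolecular aldol addition of the methyl ketone to the ring ketone, the known cyclisation of cis-ene-1,4-diones to 4-hydroxycyclopent-2-enones; E and Z isomers should interconvert through the dienolate and only Z can close, and dehydration of the product is blocked because it would give a cyclopentadienone.

Step 6
Reactants: 8 (5S,8R)-8a-hydroxy-3,8-dimethyl-5-(prop-1-en-2-yl)-4,5,6,7,8,8a-hexahydroazulen-2(1H)-one
Product: 9 (2S,5S,8R)-3,8-dimethyl-5-(prop-1-en-2-yl)-2,4,5,6,7,8-hexahydroazulene-2,8a(1H)-diol (3′S carbinol, both C1′ epimers)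
Conditions: (R)-2-methyl-CBS-oxazaborolidine (0.2 equiv), catecholborane, toluene, −78 °C; then MeOH
Reagents that add atoms: none
Why: Corey–Bakshi–Shibata reduction: with the α-methyl alkenyl branch as the large group, the (R)-catalyst should deliver hydride to give the S carbinol under reagent control, and catecholborane at −78 °C should leave the isopropenyl group and the tertiary alcohol alone.

Step 7
Reactants: 10 pristimerin
Product: 11 3-O-(4-methoxybenzyl)pristimerin
Conditions: 4-methoxybenzyl chloride, K2CO3, DMF, rt
Reagents that add atoms: 4-methoxybenzyl chloride, COc1ccc(CCl)cc1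
Why: Williamson O-alkylation of the only hydroxyl of 10, a vinylogous acid; done at the quinone methide stage it marks O3 and leaves O2 as a carbonyl, so the catechol oxygens are differentiated without a selective step.

Step 8
Reactants: 11 3-O-(4-methoxybenzyl)pristimerin
Product: 12 methyl 2-hydroxy-3-(4-methoxybenzyloxy)-24-nor-D:A-friedooleana-1,3,5(10),7-tetraen-29-oate
Conditions: NaBH4, THF–MeOH, 0 °C, argon
Reagents that add atoms: none
Why: 1,6-Addition of hydride to C6 of the quinone methide aromatises ring A and reveals O2–H as the only phenol, as in the known borohydride reduction of pristimerin-type quinone methides; the hindered ester should survive.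

Step 9
Reactants: 9 (2S,5S,8R)-3,8-dimethyl-5-(prop-1-en-2-yl)-2,4,5,6,7,8-hexahydroazulene-2,8a(1H)-diol; 12 methyl 2-hydroxy-3-(4-methoxybenzyloxy)-24-nor-D:A-friedooleana-1,3,5(10),7-tetraen-29-oate
Product: 13 methyl 2-{[(2R,5S,8R)-8a-hydroxy-3,8-dimethyl-5-(prop-1-en-2-yl)-1,2,4,5,6,7,8,8a-octahydroazulen-2-yl]oxy}-3-(4-methoxybenzyloxy)-24-nor-D:A-friedooleana-1,3,5(10),7-tetraen-29-oate
Conditions: PPh3, DIAD, toluene, 0 °C → rt
Reagents that add atoms: none
Why: Mitsunobu etherification: the phenol displaces the activated secondary allylic alcohol by SN2 with inversion (3′S to 3′R); the tertiary alcohol is inert and SN2′ attack at the fully substituted C5′ is blocked.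

Step 10
Reactants: 13 methyl 2-{[(2R,5S,8R)-8a-hydroxy-3,8-dimethyl-5-(prop-1-en-2-yl)-1,2,4,5,6,7,8,8a-octahydroazulen-2-yl]oxy}-3-(4-methoxybenzyloxy)-24-nor-D:A-friedooleana-1,3,5(10),7-tetraen-29-oate
Product: 14 the C7=C8 isomer of 15 (C6 is CH2, C8 is sp2; dioxane, C3′, C4′ and C1′=C5′ as in the target)
Conditions: TFA (5 vol %), anisole, CH2Cl2, −20 → 0 °C
Reagents that add atoms: none
Why: Acid ionises the tertiary allylic C1′ carbinol (either epimer) to the C1′–C5′–C4′ allyl cation while the 4-methoxybenzyl group leaves O3 (taken up by anisole), and O3 closes onto C4′; the double bond ends in the tetrasubstituted C1′=C5′ position. The closest known reaction type is the acid-mediated dehydrative SN1′ cycloetherification of phenols with tertiary allylic alcohols, here combined with acid cleavage of an aryl 4-methoxybenzyl ether. The dioxane ring closes in a 6-exo mode at the C4′ terminus; attack at the other terminus C1′ would need a bridged eight-membered ring and is excluded by the O2–C3′ tether. The new quaternary stereocentre C4′ is controlled by that same tether: O3 can reach C4′ only on the face that bears the C3′–O2 bond, so the ring fusion is cis and C4′ takes its configuration from the CBS-set, Mitsunobu-inverted C3′, not from C10′. The step needs O-attack to win over C-attack and over proton loss from the cation; the only free aromatic position, C1, is ortho to the quaternary C9 and too crowded for a Friedel–Crafts closure, and the intramolecular oxygen is held next to C4′. It also needs the tertiary carbinol to ionise before the secondary allylic aryl ether at C3′ or the isopropenyl group react, which dilute acid at low temperature and a prompt quench should secure.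

Step 11
Reactants: 14 the C7=C8 isomer of 15
Product: 15 CNP0222748.1
Conditions: KOtBu (0.3 equiv), DMSO, 25 °C
Reagents that add atoms: none
Why: Base-mediated prototropic shift of the skipped (1,4-dihydronaphthalene-type) olefin into conjugation with ring A through the benzylic and allylic C6 carbanion; C8 should be protonated on the α face because the β face is covered by the axial C9 and C14 methyls, which gives the trans B/C junction of the target.

## Compound list

1 | (S)-carvone, (5S)-2-methyl-5-(prop-1-en-2-yl)cyclohex-2-en-1-one | CC1=CC[C@@H](CC1=O)C(C)=C | starting material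
2 | (2R,5S)-2-methyl-5-(prop-1-en-2-yl)cyclohexan-1-one (cis-dihydrocarvone) | C[C@@H]1CC[C@@H](CC1=O)C(C)=C | intermediate
3 | (2R,5S)-2-methyl-5-(prop-1-en-2-yl)-7-(trimethylsilyl)cycloheptan-1-one (C7 epimers) | C[C@@H]1CC[C@@H](CC([Si](C)(C)C)C1=O)C(C)=C | intermediate
4 | (2R,5S)-2-methyl-5-(prop-1-en-2-yl)cycloheptan-1-one | C[C@@H]1CC[C@@H](CCC1=O)C(C)=C | intermediate
5 | butane-2,3-dione | CC(=O)C(C)=O | starting material
6 | (2R,5S)-7-(2-hydroxy-3-oxobutan-2-yl)-2-methyl-5-(prop-1-en-2-yl)cycloheptan-1-one (mixture at C7 and the carbinol) | CC(=O)C(C)(O)C1C[C@@H](C(C)=C)CC[C@@H](C)C1=O | intermediate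
7 | (2R,5S)-2-methyl-7-(3-oxobutan-2-ylidene)-5-(prop-1-en-2-yl)cycloheptan-1-one (Z isomer drawn; E also forms) | CC(=O)/C(C)=C1/C[C@@H](C(C)=C)CC[C@@H](C)C1=O | intermediate
8 | (5S,8R)-8a-hydroxy-3,8-dimethyl-5-(prop-1-en-2-yl)-4,5,6,7,8,8a-hexahydroazulen-2(1H)-one (C8a epimers) | CC1=C2C[C@@H](C(C)=C)CC[C@@H](C)C2(O)CC1=O | intermediate
9 | (2S,5S,8R)-3,8-dimethyl-5-(prop-1-en-2-yl)-2,4,5,6,7,8-hexahydroazulene-2,8a(1H)-diol (C8a epimers) | CC1=C2C[C@@H](C(C)=C)CC[C@@H](C)C2(O)C[C@@H]1O | intermediate
10 | pristimerin | CC1=C(O)C(=O)C=C2C1=CC=C1[C@@]2(C)CC[C@@]2(C)[C@@H]3C[C@](C)(C(=O)OC)CC[C@]3(C)CC[C@]12C | starting material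
11 | 3-O-(4-methoxybenzyl)pristimerin | CC1=C(OCc2ccc(OC)cc2)C(=O)C=C2C1=CC=C1[C@@]2(C)CC[C@@]2(C)[C@@H]3C[C@](C)(C(=O)OC)CC[C@]3(C)CC[C@]12C | intermediate
12 | methyl 2-hydroxy-3-(4-methoxybenzyloxy)-24-nor-D:A-friedooleana-1,3,5(10),7-tetraen-29-oate | Cc1c(OCc2ccc(OC)cc2)c(O)cc2c1CC=C1[C@@]2(C)CC[C@@]2(C)[C@@H]3C[C@](C)(C(=O)OC)CC[C@]3(C)CC[C@]12C | intermediate
13 | O2-(3′R)-guaienyl ether of 12 with free C1′ tertiary alcohol (C1′ epimers) | CC1=C2C[C@@H](C(C)=C)CC[C@@H](C)C2(O)C[C@H]1Oc1cc2c(c(C)c1OCc1ccc(OC)cc1)CC=C1[C@@]2(C)CC[C@@]2(C)[C@@H]3C[C@](C)(C(=O)OC)CC[C@]3(C)CC[C@]12C | intermediate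
14 | C7=C8 isomer of the target (C6 is CH2) | C=C(C)[C@H]1CC[C@@H](C)C2=C(C1)[C@]1(C)Oc3c(cc4c(c3C)CC=C3[C@@]4(C)CC[C@@]4(C)[C@@H]5C[C@](C)(C(=O)OC)CC[C@]5(C)CC[C@]34C)O[C@@H]1C2 | intermediate
15 | CNP0222748.1 | C=C(C)[C@H]1CC[C@@H](C)C2=C(C1)[C@]1(C)Oc3c(cc4c(c3C)C=C[C@H]3[C@@]4(C)CC[C@@]4(C)[C@@H]5C[C@](C)(C(=O)OC)CC[C@]5(C)CC[C@]34C)O[C@@H]1C2 | target

## Step count and risk

Total step count: 11. Longest linear sequence: 9 (steps 1 to 6, then 9 to 11); the triterpene branch (steps 7 and 8) joins at step 9.

Steps least certain to work

Step 10 (key step). The most likely failure is loss of a proton from the allyl cation to give dienes, in competition with ring closure. The tertiary allylic ether of the product may also re-ionise if the acid exposure is too long. Both would show up as elimination products or as erosion at C3′. The fallback separates unmasking from ring closure, so that the closure no longer passes through a free cation in strong acid. It sets out from 10 and comes back at 14. Pristimerin is alkylated with allyl bromide and K2CO3 to 3-O-allylpristimerin F1. NaBH4 reduction gives the 2-hydroxy-3-allyloxy arene F2, and Mitsunobu coupling with 9 gives the allyl-protected ether F3. Pd(PPh3)4 with morpholine removes the allyl group under neutral conditions to give the free O3 phenol F4. The ring is then closed by gold-catalysed dehydrative allylic etherification (Ph3PAuCl/AgOTf, CH2Cl2, molecular sieves), a formal SN2′ process, to give 14.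

Step 5. The most likely failure is epimerisation of the methyl-bearing centre (C10′) through enolisation of the ring ketone while the E isomer of 7 waits to isomerise, together with incomplete E-to-Z interconversion. The fallback makes only the Z isomer under neutral conditions and closes the ring under kinetic control. It sets out from 7 and comes back at 8. Zn in AcOH reduces the ene-dione to the saturated 1,4-diketone F5. Paal–Knorr cyclodehydration (pyridinium p-toluenesulfonate, toluene) gives the fused 2,3-dimethylfuran F6. Dye-sensitised photo-oxygenation of the furan, followed by dimethyl sulfide, returns 7 as the Z isomer alone. LiN(SiMe3)2 at −78 °C, which deprotonates only the unhindered acetyl methyl, then closes 8.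

Step 9. The most likely failure is elimination of the activated allylic alcohol to a cyclopentadiene, or a sluggish SN2 attack next to the tetrasubstituted alkene. The fallback forms the same bond with net retention through a π-allyl complex. It sets out from 8 and comes back at 13. The enantiomeric catalyst, (S)-2-methyl-CBS-oxazaborolidine, with catecholborane gives the 3′R diol F7. Methyl chloroformate and pyridine acylate only the secondary alcohol, giving carbonate F8. Pd(PPh3)4 with phenol 12 then gives 13 by ionisation and attack of the phenoxide at the less hindered C3′ terminus (double inversion).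

Step 11. The most likely failure is incomplete olefin migration, or slow deprotonation at other allylic positions and attack on the ester under prolonged basic conditions. The fallback installs the C8 hydrogen and the C6=C7 bond by hydroboration and anti elimination. It sets out from 12 and comes back at 15. BH3·SMe2 and then NaBO3 add to C7=C8 of 12 from the open α face to give the 7α-hydroxy-8α-H phenol F9. Mitsunobu coupling with 9 gives ether F10; the C7 carbinol, next to a methine between two quaternary carbons, should be too hindered to compete. TFA with anisole closes the dioxane as in step 10 to give the 7α-alcohol F11. MsCl and Et3N followed by DBU then eliminate in an anti E2 sense; only the 6β-hydrogen is antiperiplanar to the 7α leaving group, so the C6=C7 bond of 15 forms.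

## Further compounds

F1 | step 10 | 3-O-allylpristimerin | CC1=C(OCC=C)C(=O)C=C2C1=CC=C1[C@@]2(C)CC[C@@]2(C)[C@@H]3C[C@](C)(C(=O)OC)CC[C@]3(C)CC[C@]12C
F2 | step 10 | methyl 3-allyloxy-2-hydroxy-24-nor-D:A-friedooleana-1,3,5(10),7-tetraen-29-oate | Cc1c(OCC=C)c(O)cc2c1CC=C1[C@@]2(C)CC[C@@]2(C)[C@@H]3C[C@](C)(C(=O)OC)CC[C@]3(C)CC[C@]12C
F3 | step 10 | allyl analogue of 13 (O3-allyl, C1′ epimers) | CC1=C2C[C@@H](C(C)=C)CC[C@@H](C)C2(O)C[C@H]1Oc1cc2c(c(C)c1OCC=C)CC=C1[C@@]2(C)CC[C@@]2(C)[C@@H]3C[C@](C)(C(=O)OC)CC[C@]3(C)CC[C@]12C
F4 | step 10 | free O3 phenol corresponding to 13 (C1′ epimers) | CC1=C2C[C@@H](C(C)=C)CC[C@@H](C)C2(O)C[C@H]1Oc1cc2c(c(C)c1O)CC=C1[C@@]2(C)CC[C@@]2(C)[C@@H]3C[C@](C)(C(=O)OC)CC[C@]3(C)CC[C@]12C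
F5 | step 5 | (2R,5S)-2-methyl-7-(3-oxobutan-2-yl)-5-(prop-1-en-2-yl)cycloheptan-1-one (mixture at the two new centres) | CC(=O)C(C)C1C[C@@H](C(C)=C)CC[C@@H](C)C1=O
F6 | step 5 | (5S,8R)-2,3,8-trimethyl-5-(prop-1-en-2-yl)-5,6,7,8-tetrahydro-4H-cyclohepta[b]furan | Cc1oc2c(c1C)C[C@@H](C(C)=C)CC[C@H]2C
F7 | step 9 | (2R,5S,8R)-3,8-dimethyl-5-(prop-1-en-2-yl)-2,4,5,6,7,8-hexahydroazulene-2,8a(1H)-diol (3′ epimer of 9) | CC1=C2C[C@@H](C(C)=C)CC[C@@H](C)C2(O)C[C@H]1O
F8 | step 9 | 2-O-(methoxycarbonyl) derivative of the 3′R diol | CC1=C2C[C@@H](C(C)=C)CC[C@@H](C)C2(O)C[C@H]1OC(=O)OC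
F9 | step 11 | methyl 2,7α-dihydroxy-3-(4-methoxybenzyloxy)-24-nor-D:A-friedooleana-1,3,5(10)-trien-29-oate (8α-H) | Cc1c(OCc2ccc(OC)cc2)c(O)cc2c1C[C@@H](O)[C@H]1[C@@]2(C)CC[C@@]2(C)[C@@H]3C[C@](C)(C(=O)OC)CC[C@]3(C)CC[C@]12C
F10 | step 11 | 7α-hydroxy-7,8-dihydro (8α-H) analogue of 13 | CC1=C2C[C@@H](C(C)=C)CC[C@@H](C)C2(O)C[C@H]1Oc1cc2c(c(C)c1OCc1ccc(OC)cc1)C[C@@H](O)[C@H]1[C@@]2(C)CC[C@@]2(C)[C@@H]3C[C@](C)(C(=O)OC)CC[C@]3(C)CC[C@]12C
F11 | step 11 | 7α-hydroxy-6,7-dihydro derivative of 15 | C=C(C)[C@H]1CC[C@@H](C)C2=C(C1)[C@]1(C)Oc3c(cc4c(c3C)C[C@@H](O)[C@H]3[C@@]4(C)CC[C@@]4(C)[C@@H]5C[C@](C)(C(=O)OC)CC[C@]5(C)CC[C@]34C)O[C@@H]1C2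
A1 | alternative 1 | 8α-H o-quinone tautomer of pristimerin (methyl 2,3-dioxo-24-nor-D:A-friedooleana-1(10),4,6-trien-29-oate) | CC1=C2C=C[C@H]3[C@](C)(C2=CC(=O)C1=O)CC[C@@]4(C)[C@@H]5C[C@](C)(C(=O)OC)CC[C@]5(C)CC[C@]34C
A2 | alternative 1 | (7S,10R)-guaia-1(5),3,11-triene | CC1=CCC2=C1C[C@@H](C(C)=C)CC[C@H]2C
A3 | alternative 2 | pristimerol (methyl 2,3-dihydroxy-24-nor-D:A-friedooleana-1,3,5(10),7-tetraen-29-oate) | Cc1c(O)c(O)cc2c1CC=C1[C@@]2(C)CC[C@@]2(C)[C@@H]3C[C@](C)(C(=O)OC)CC[C@]3(C)CC[C@]12C
A4 | alternative 2 | cis-1′,3′-bis(methoxycarbonyloxy)guaia-4′,11′-diene | CC1=C2C[C@@H](C(C)=C)CC[C@@H](C)[C@]2(OC(=O)OC)C[C@H]1OC(=O)OC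
A5 | alternative 3 | (S)-3-methyl-6-(prop-1-en-2-yl)deca-1,2-dien-8-yne | CC#CC[C@@H](C(C)=C)CCC(C)=C=C
A6 | alternative 3 | (7S)-guaia-1(10),4,11-trien-3-one | CC1=C2C[C@@H](C(C)=C)CCC(C)=C2CC1=O
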